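The constants of this flask are not to hand, so two of us read what they must be from the runs so far. The flask asked about is the teal run followed on to 4.0 h; the violet run had the same substrate but less coupling partner.

| flask | substrate | coupling partner | remark | time |
|---|---|---|---|---|
| teal | 0.050 M | 0.0525 M | the very flask that is asked about, followed so far |  |
| violet | 0.050 M | 0.035 M | run made earlier |  |
| flask | 0.050 M | 0.0525 M |  | 4.0 h |

| run | time / min | isomer of the product A / % | target / % |
|---|---|---|---|
| teal | 3.00 | 4 | 3 |
| teal | 8.00 | 5 | 13 |
| teal | 20.0 | 11 | 18 |
| teal | 40.0 | 15 | 26 |
| violet | 8.00 | 0 | 7 |
| violet | 20.0 | 6 | 12 |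
| violet | 40.0 | 13 | 19 |
| violet | 90.0 | 16 | 21 |

(standard deviation of a reading: 2 percentage points)

- share of isomer of the product A in isomer of the product A plus target at 40 s
- share of isomer of the product A in isomer of the product A plus target at 12 min
- share of isomer of the product A in isomer of the product A plus target at 4.0 h

- what was read earlier has a scatter of 2 percentage points, one standard deviation

We both start from the opening share (the selectivity under kinetic control), isomer of the product A over isomer plus target. Pooled over the two readings at 20.0 min, one from each run, it reads 36.2%.

The one who made the forecast holds this share nearly steady, reading “parallel formation at a roughly constant share near 37%” with a slow upward drift allowed. The forecast is 30% at 40 s, 35% at 12 min and 44% at 4.0 h.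

I hold that target is also being lost. In the violet run from 20.0 min to 90.0 min, isomer of the product A gains 10 percentage points. At the opening share that goes with 18 points of target, but target gains 9 points, so I reckon that 8.6 points went elsewhere from a mean target of 16.5%. Taken as first-order, these figures give 1.54 h as the time in which target, its feed set aside, falls to half: the loss half-life of target. It is a rough reading, since each term carries the scatter of 2 points.

Now I join the two ends. Early, the share is the opening share. Late, I carry this half-life from the violet run over to the teal flask, cut the feed at the last teal reading, 40.0 min, and let target shrink by the factor 0.224 up to 4.0 h. Isomer of the product A then stands at the opening share and target at the rest of the product times that factor. No charge enters, and my share for the teal flask at 4.0 h is 71.7%. The feed in fact goes on, so I expect the flask a little lower.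

The flask gives 69.0% at 4.0 h, so the forecast stands 25 points low; its steady share does hold early, with 32.2% at 40 s and 33.6% at 12 min.

    coupling partner ⇌ dormant form (K = 15.0, k = 7.73 × 10⁻⁵ s⁻¹)
    target ⇌ isomer of the product B (K = 18.0, k = 8.14 × 10⁻⁵ s⁻¹)
    substrate + coupling partner ⇌ target (K = 61.5 M⁻¹, k = 0.00551 M⁻¹ s⁻¹)
    substrate + coupling partner ⇌ isomer of the product A (K = 701 M⁻¹, k = 0.00261 M⁻¹ s⁻¹)

In the flask, target and isomer of the product A stand level at 23.8% each after 1.91 h. Starting level there with the feed set aside, 1.36 loss half-lives of 1.54 h reckon to 71.9% at 4.0 h. My reckoning from the loss half-life holds no charge, so it stays at 71.7% for the neighbour charged with 0.013 M of coupling partner, and that neighbour gives 69.3% at 4.0 h, from target at 3.75% and isomer of the product A at 8.46%.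

The readings come from a simulation from invented constants; the scatter is artificial.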